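**Strategy.** Each terminal ring (ring A: C1 ring ketone, C2 propionyl-bearing carbon, C3 and C5 enol carbons, C4 bridge-bearing carbon, C6 the CMe2 carbon) is a filicinic acid. The plan cuts it into an isobutyrate unit (C6–C1) and an acetoacetyl unit (C2–C3–C4–C5). In the key step the lithium enolate of methyl isobutyrate opens diketene (both commercial): release of β-lactone strain drives formation of the hindered C5–C6 bond at the quaternary carbon, and Dieckmann closure of the resulting 2,2-dimethyl-3,5-dioxohexanoate forms C1–C2 in the same flask. Propionylation and Mannich-type methylene bridging to a methylenebis(propionylphloroglucinol) core then assemble the tetramer.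

Key step: step 1

Remark on the chemistry: the target has no stereocentre and is drawn, like every enolised β-triketone here, as one tautomer of a rapidly equilibrating set. Filicinic acid 4 is mirror-symmetric through C6 and C3, so C2 and C4 are equivalent in it and step 2 gives one compound whichever of them is acylated.

Step 1
Reactants: 1 methyl isobutyrate; 2 diketene (4-methylideneoxetan-2-one)
Product: 4 filicinic acid (4,4-dimethylcyclohexane-1,3,5-trione in its dienol form), via lithium enolate of methyl 2,2-dimethyl-3,5-dioxohexanoate 3 (not isolated)
Conditions: LiN(iPr)2 (1.05 equiv), THF, −78 °C; 2 (1.0 equiv) added slowly, −78 °C; then LiN(iPr)2 (1.3 equiv), −78 °C to 40 °C; aq. HCl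
Reagents that add atoms: none
Why: The fully substituted lithium enolate of 1 attacks the lactone carbonyl of 2 and the strained four-membered ring opens by acyl–oxygen cleavage (Claisen-type C-acetoacetylation), which forms the hindered C5–C6 bond at the quaternary carbon and leaves the lithium diketonate of 3. The second portion of LiN(iPr)2 removes a proton from the terminal methyl group, the only enolisable position left, and this carbon of the 1,3-diketone dianion attacks the ester carbonyl, which cannot enolise because its α-carbon is quaternary, forming C1–C2 with loss of methoxide (Dieckmann condensation). The closest known reaction types are the acetoacetylation of oxygen, nitrogen and carbon nucleophiles by diketene and the Dieckmann closure of 2,2-dialkyl-3,5-dioxohexanoates to cyclohexane-1,3,5-triones. Ring A closes in a 6-(enolendo)-exo-trig acyl substitution, and no stereocentre is formed. The step needs addition to the lactone carbonyl to win over proton abstraction from 2, which slow addition of 2 to the cold enolate and the relief of β-lactone strain should secure. It also needs closure through carbon and not oxygen, which should follow because the terminal carbanion is the most reactive site that reaches the ester through a six-membered transition state and the trione dianion is a thermodynamic sink.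

Step 2
Reactants: 4 filicinic acid
Product: 5 propionylfilicinic acid (3,5-dihydroxy-6,6-dimethyl-2-propanoylcyclohexa-2,4-dien-1-one)
Conditions: EtCOCl (1.05 equiv), AlCl3 (3 equiv), CH2Cl2/MeNO2, 0 °C to rt; aq. HCl
Reagents that add atoms: propionyl chloride CCC(Cl)=O
Why: Friedel–Crafts C-acylation of the electron-rich dienol of 4 should take place at C2 (equivalent to C4), any enol ester formed first shifting to carbon under the same Lewis acid (Fries-type), and the aluminium-chelated β-triketone produced is deactivated toward a second acylation.

Step 3
Reactants: 6 flopropione (1-(2,4,6-trihydroxyphenyl)propan-1-one), two molecules per product, used in excess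
Product: 8 3,3'-methylenebis(2,4,6-trihydroxypropiophenone), via hydroxymethylflopropione 7 (not isolated)
Conditions: 37% aq. CH2O (0.3 equiv relative to 6), 1 M aq. NaOH, 0 °C to rt; aq. HCl; excess 6 recovered
Reagents that add atoms: formaldehyde C=O
Why: Base-mediated hydroxymethylation of the phloroglucinolate of 6 gives 7, whose benzylic hydroxyl is displaced by the ring carbon of a second phenolate (phenol–formaldehyde condensation of Friedel–Crafts type), and the threefold excess of 6 over formaldehyde should hold the condensation at the dimer stage.

Step 4
Reactants: 8 3,3'-methylenebis(2,4,6-trihydroxypropiophenone); 5 propionylfilicinic acid (2.2 equiv)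
Product: 10 target tetramer CNP0541376.0, via bis-Mannich base 9 (not isolated)
Conditions: CH2(NMe2)2 (2.2 equiv), 1,4-dioxane, 50 °C; volatiles removed; then 5 (2.2 equiv), 1,4-dioxane, 90 °C
Reagents that add atoms: bis(dimethylamino)methane CN(C)CN(C)C
Why: Mannich aminomethylation takes the single free ring carbon of each phloroglucinol ring of 8, and on heating the acidic enol 5 protonates each benzylic amine, dimethylamine is lost and C4 of 5 adds to the quinone-methide-type acceptor so formed (elimination then Michael addition), homocoupling being excluded because 9 has no free ring CH and 5 has no electrophilic site.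

**Compound list**
1 | methyl isobutyrate (methyl 2-methylpropanoate) | COC(=O)C(C)C | starting material
2 | diketene (4-methylideneoxetan-2-one) | C=C1CC(=O)O1 | starting material
3 | methyl 2,2-dimethyl-3,5-dioxohexanoate (formed as its lithium enolate) | COC(=O)C(C)(C)C(=O)CC(C)=O | intermediate
4 | filicinic acid (3,5-dihydroxy-4,4-dimethylcyclohexa-2,5-dien-1-one) | CC1(C)C(O)=CC(=O)C=C1O | intermediate
5 | propionylfilicinic acid (3,5-dihydroxy-6,6-dimethyl-2-propanoylcyclohexa-2,4-dien-1-one) | CCC(=O)C1=C(O)C=C(O)C(C)(C)C1=O | intermediate
6 | flopropione (1-(2,4,6-trihydroxyphenyl)propan-1-one) | CCC(=O)c1c(O)cc(O)cc1O | starting material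
7 | hydroxymethylflopropione (1-[2,4,6-trihydroxy-3-(hydroxymethyl)phenyl]propan-1-one) | CCC(=O)c1c(O)cc(O)c(CO)c1O | intermediate
8 | 3,3'-methylenebis(2,4,6-trihydroxypropiophenone) | CCC(=O)c1c(O)cc(O)c(Cc2c(O)cc(O)c(C(=O)CC)c2O)c1O | intermediate
9 | bis-Mannich base (5,5'-bis[(dimethylamino)methyl] derivative of 8) | CCC(=O)c1c(O)c(CN(C)C)c(O)c(Cc2c(O)c(CN(C)C)c(O)c(C(=O)CC)c2O)c1O | intermediate
10 | target tetramer CNP0541376.0 (propionylfilicinic acid–CH2–propionylphloroglucinol–CH2–propionylphloroglucinol–CH2–propionylfilicinic acid) | CCC(=O)C1=C(O)C(Cc2c(O)c(Cc3c(O)c(CC4=C(O)C(C)(C)C(=O)C(C(=O)CC)=C4O)c(O)c(C(=O)CC)c3O)c(O)c(C(=O)CC)c2O)=C(O)C(C)(C)C1=O | target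

**Total step count:** 4. **Longest linear sequence:** 3 steps (steps 1, 2 and 4); step 3 is a one-step branch.

**Steps most likely to fail**

Step 1. The enolate may abstract a proton from diketene or start its anionic oligomerisation instead of adding to the lactone carbonyl, or the dianion may close through oxygen to an enol lactone. The fallback sets out from 1 and comes back to the route at 4; it forms the same two bonds under neutral thermal conditions and in separate stages. Compound 1 is converted with LiN(iPr)2 and Me3SiCl in THF at −78 °C into its silyl ketene acetal, 1-methoxy-2-methyl-1-(trimethylsilyloxy)prop-1-ene F1. F1 is heated in toluene at 110 °C with commercial 2,2,6-trimethyl-4H-1,3-dioxin-4-one, which loses acetone to give acetylketene. The ketene should acylate F1 at carbon (hetero-Diels–Alder addition, then ring opening with silyl transfer) to give the silyl enol ether methyl (Z)-2,2-dimethyl-3-oxo-5-(trimethylsilyloxy)hex-4-enoate F2. Dilute aqueous acid should then give 3, now isolated, and NaOMe in MeOH at reflux should close 3 to 4 by Dieckmann condensation.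

Step 3. Over-condensation may occur, because the second free ring position of 6 and of the product also reacts with formaldehyde, so trimers and higher oligomers may form. The fallback sets out from 6 and comes back at 8; it separates the electrophilic from the nucleophilic partner. An excess of 6 is treated with CH2(NMe2)2 in 1,4-dioxane at 50 °C to give the mono-Mannich base 1-[3-[(dimethylamino)methyl]-2,4,6-trihydroxyphenyl]propan-1-one F3, which is freed from unreacted 6 by acid–base extraction. F3 is then heated with an excess of 6 in 1,4-dioxane at 90 °C, where loss of dimethylamine and trapping at the ring carbon of 6 should give 8.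

Step 4. The methylene bridges may exchange through reversible retro-Friedel–Crafts fragmentation at 90 °C, and the second coupling may stay incomplete, giving mixtures of homologues. The fallback sets out from 5 and 6 and comes back at 10; it forms the outer bridges first and the central bridge last, in the cold, and does not need 8. The mono-Mannich base F3 (made from 6 as described for step 3) is heated with 5 (1 equiv) in 1,4-dioxane at 80 °C to give the heterodimer 2-[(2,4,6-trihydroxy-3-propanoylphenyl)methyl]-substituted propionylfilicinic acid F4. F4 has a single free aromatic CH and should dimerise with 37% aq. CH2O (0.5 equiv) in dilute aq. NaOH at 0 °C to give only 10.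

**Further compounds**
F1 | step 1 | 1-methoxy-2-methyl-1-(trimethylsilyloxy)prop-1-ene | COC(O[Si](C)(C)C)=C(C)C
F2 | step 1 | methyl (Z)-2,2-dimethyl-3-oxo-5-(trimethylsilyloxy)hex-4-enoate | COC(=O)C(C)(C)C(=O)/C=C(\O[Si](C)(C)C)C
F3 | step 3 | 1-[3-[(dimethylamino)methyl]-2,4,6-trihydroxyphenyl]propan-1-one | CCC(=O)c1c(O)cc(O)c(CN(C)C)c1O
F4 | step 4 | propionylfilicinic acid–CH2–propionylphloroglucinol heterodimer | CCC(=O)C1=C(O)C(Cc2c(O)cc(O)c(C(=O)CC)c2O)=C(O)C(C)(C)C1=O
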